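**Plan**

- Retrosynthesis: after the protecting groups, the two O–CH3 bonds of ring A (ester and C3 ether) are cut first. Ring A (the methyl benzoate ring: C1 CO2Me, C2 OAr, C3 OMe, C5 OH) is then opened at its C1–C2 bond. Oxygen on C3 and C5 with a carboxyl carbon on C1 mark it as a cyclised 2,4,6-trioxoheptanoate whose terminal carbon (C2 of ring A) already bears the aryloxy group; that chain is a ring-opened 6-(aryloxymethyl)-4-oxo-4H-pyran-2-carboxylate.
- The ArO–CH2 bond is cut last, giving a ring B phenol (from 2,6-dihydroxy-4-methylbenzoic acid) and the mono-alcohol of dimethyl chelidonate.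
- Forward: ring B is bought and dressed (tert-butyl ester, chlorine, TIPS/MOM differentiation of its two hydroxyls) and joined to the pyranone arm by a Mitsunobu ether bond at a CH2 carbon. Ring A is then grown around that carbon by Ba(OH)2 opening and aldol recyclisation; esterification, 5-O-silylation, 3-O-methylation and two unmasking steps finish.
- Stereochemistry: the target has no stereocentre; only positional selectivity must be controlled, and it is set by the symmetry of the ring B diol and by steric differentiation of hydroxyl pairs.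

Key step: step 8

Remark: ring A is numbered C1 (CO2Me), C2 (OAr), C3 (OMe), C5 (OH); ring B is the chlorinated salicylic acid ring; both starting acids are taken as commercial.

**Route**

Step 1
Reactants: 1 2,6-dihydroxy-4-methylbenzoic acid
Product: 2 tert-butyl 2,6-dihydroxy-4-methylbenzoate
Conditions: tert-butyl N,N'-diisopropylcarbamimidate (1.5 equiv), THF, rt
Reagents that add atoms: tert-butyl N,N'-diisopropylcarbamimidate, CC(C)N=C(NC(C)C)OC(C)(C)C
Why: Esterification by O-alkylation of the carboxylate with the protonated isourea needs no attack at the hindered carbonyl and runs neutral at room temperature, which should spare the decarboxylation-prone acid and leave the chelated phenols untouched.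

Step 2
Reactants: 2 tert-butyl 2,6-dihydroxy-4-methylbenzoate
Product: 3 tert-butyl 3-chloro-2,6-dihydroxy-4-methylbenzoate
Conditions: NCS (1.0 equiv), MeCN, 0 °C to rt
Reagents that add atoms: N-chlorosuccinimide, O=C1CCC(=O)N1Cl
Why: Electrophilic aromatic chlorination of the symmetric diol can give only one monochloride, because C3 and C5 are equivalent (each ortho to one hydroxyl and para to the other), and the first chlorine slows a second substitution.

Step 3
Reactants: 3 tert-butyl 3-chloro-2,6-dihydroxy-4-methylbenzoate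
Product: 4 tert-butyl 3-chloro-2-hydroxy-4-methyl-6-[(triisopropylsilyl)oxy]benzoate
Conditions: TIPSCl (1.05 equiv), imidazole, DMF, 0 °C to rt
Reagents that add atoms: chlorotriisopropylsilane, CC(C)[Si](Cl)(C(C)C)C(C)C
Why: Sterically controlled O-silylation should take O6, which has one open flank (H-5), whereas O2 is wedged between chlorine and the tert-butyl ester.

Step 4
Reactants: 4 tert-butyl 3-chloro-2-hydroxy-4-methyl-6-[(triisopropylsilyl)oxy]benzoate
Product: 6 tert-butyl 3-chloro-6-hydroxy-2-(methoxymethoxy)-4-methylbenzoate, via silyl MOM ether 5 (not isolated)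
Conditions: NaH, MOMCl, THF, 0 °C to rt; MeOH quench; then TBAF, 0 °C; aq NH4Cl
Reagents that add atoms: chloromethyl methyl ether, COCCl
Why: Williamson-type O-alkylation of the sodium phenoxide by the small, reactive chloromethyl ether caps the hindered hydroxyl, and fluoride then cleaves only the aryl silyl ether, leaving acetal, tert-butyl ester and aryl chloride intact.

Step 5
Reactants: 7 chelidonic acid (4-oxo-4H-pyran-2,6-dicarboxylic acid)
Product: 8 dimethyl 4-oxo-4H-pyran-2,6-dicarboxylate
Conditions: MeOH, H2SO4 (cat.), reflux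
Reagents that add atoms: methanol, CO
Why: Fischer esterification of both carboxyl groups should proceed cleanly, since the 4-pyranone ring is stable to acid.

Step 6
Reactants: 8 dimethyl 4-oxo-4H-pyran-2,6-dicarboxylate
Product: 9 methyl 6-(hydroxymethyl)-4-oxo-4H-pyran-2-carboxylate
Conditions: NaBH4 (0.6 equiv), MeOH–CH2Cl2, −10 °C
Reagents that add atoms: none
Why: Borohydride reduction of an ester activated by the adjacent ring oxygen (as in pyridine-2,6-dicarboxylates) should occur at low temperature without touching the vinylogous-ester C4 carbonyl, and limiting hydride stops the desymmetrising reduction at the mono-alcohol.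

Step 7
Reactants: 6 tert-butyl 3-chloro-6-hydroxy-2-(methoxymethoxy)-4-methylbenzoate; 9 methyl 6-(hydroxymethyl)-4-oxo-4H-pyran-2-carboxylate
Product: 10 methyl 6-{[2-(tert-butoxycarbonyl)-4-chloro-3-(methoxymethoxy)-5-methylphenoxy]methyl}-4-oxo-4H-pyran-2-carboxylate
Conditions: PPh3, DIAD, THF, 0 °C to rt
Reagents that add atoms: none
Why: Mitsunobu etherification joins the sufficiently acidic, singly ortho-substituted phenol to the primary alcohol by SN2 at the oxyphosphonium carbon, without any base that could open the pyranone.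

Step 8
Reactants: 10 methyl 6-{[2-(tert-butoxycarbonyl)-4-chloro-3-(methoxymethoxy)-5-methylphenoxy]methyl}-4-oxo-4H-pyran-2-carboxylate
Product: 13 2-[2-(tert-butoxycarbonyl)-4-chloro-3-(methoxymethoxy)-5-methylphenoxy]-3,5-dihydroxybenzoic acid, via triketo acid 11 (not isolated), via aldol carbinol 12 (not isolated)
Conditions: Ba(OH)2·8H2O (5 equiv), degassed 1,4-dioxane–H2O (1:1), Ar, rt to 50 °C; then cold 1 M HCl to pH 3
Reagents that add atoms: barium hydroxide (hydroxide oxygen), [Ba+2].[OH-].[OH-]; water, O
Why: Hydroxide saponifies the activated methyl ester and adds to an α-carbon of the 4-pyranone, whose hemiketal opens to the 2,4,6-trioxoheptanoate 11, held as a barium enolate chelate. The aryloxymethylene carbon of 11, acidified by its ketone and the aryloxy oxygen, then adds as an enolate to the α-keto carboxylate carbonyl in a 6-(enolendo)-exo-trig aldol closure that forms the C1–C2 bond of ring A and gives carbinol 12; E1cB loss of water and enolisation of the two remaining ketones deliver the benzene ring irreversibly. The closest known reaction type is the baryta-induced opening of 2,6-dimethyl-4-pyranone to heptane-2,4,6-trione with aldol recyclisation to orcinol, together with the aldol aromatisation of 3,5,7-triketo acids to resorcylic acids. No stereocentre is kept, since the two created in 12 vanish on aromatisation. The step needs constitutional selectivity only: pairing of C7 with C2 is the sole enolate–carbonyl combination that gives a six-membered carbocycle (the others would be four-membered), the carboxylate is no electrophile, and every ring–chain and aldol equilibrium stays reversible until aromatisation drains it. The doubly ortho-flanked tert-butyl ester, the MOM acetal and the aryl chloride are inert to aqueous hydroxide, and moderate temperature with the chelating barium counter-ion should hold back retro-Claisen loss of the oxalyl unit.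

Step 9
Reactants: 13 2-[2-(tert-butoxycarbonyl)-4-chloro-3-(methoxymethoxy)-5-methylphenoxy]-3,5-dihydroxybenzoic acid
Product: 14 methyl 2-[2-(tert-butoxycarbonyl)-4-chloro-3-(methoxymethoxy)-5-methylphenoxy]-3,5-dihydroxybenzoate
Conditions: MeI, KHCO3, DMF, rt
Reagents that add atoms: iodomethane, CI
Why: Carboxylate O-alkylation (SN2) is selective because hydrogen carbonate ionises the carboxylic acid but not the two phenols.

Step 10
Reactants: 14 methyl 2-[2-(tert-butoxycarbonyl)-4-chloro-3-(methoxymethoxy)-5-methylphenoxy]-3,5-dihydroxybenzoate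
Product: 15 methyl 2-[2-(tert-butoxycarbonyl)-4-chloro-3-(methoxymethoxy)-5-methylphenoxy]-3-hydroxy-5-[(triisopropylsilyl)oxy]benzoate
Conditions: TIPSCl (1.0 equiv), imidazole, CH2Cl2–DMF, −20 to 0 °C
Reagents that add atoms: chlorotriisopropylsilane, CC(C)[Si](Cl)(C(C)C)C(C)C
Why: Sterically controlled O-silylation should favour the C5 hydroxyl, flanked by two hydrogens, over the C3 hydroxyl, which sits beside the twisted aryloxy group carrying the tert-butyl ester.

Step 11
Reactants: 15 methyl 2-[2-(tert-butoxycarbonyl)-4-chloro-3-(methoxymethoxy)-5-methylphenoxy]-3-hydroxy-5-[(triisopropylsilyl)oxy]benzoate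
Product: 16 methyl 2-[2-(tert-butoxycarbonyl)-4-chloro-3-(methoxymethoxy)-5-methylphenoxy]-3-methoxy-5-[(triisopropylsilyl)oxy]benzoate
Conditions: MeI, K2CO3, dry acetone, rt
Reagents that add atoms: iodomethane, CI
Why: Williamson methylation of the only free phenol proceeds under mild carbonate conditions that the bulky aryl silyl ether and both esters tolerate.

Step 12
Reactants: 16 methyl 2-[2-(tert-butoxycarbonyl)-4-chloro-3-(methoxymethoxy)-5-methylphenoxy]-3-methoxy-5-[(triisopropylsilyl)oxy]benzoate
Product: 17 methyl 2-[2-(tert-butoxycarbonyl)-4-chloro-3-(methoxymethoxy)-5-methylphenoxy]-5-hydroxy-3-methoxybenzoate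
Conditions: TBAF, AcOH, THF, 0 °C
Reagents that add atoms: none
Why: Fluoride-induced desilylation cleaves the Si–O bond selectively, and the acetic acid buffer keeps the methyl ester and the liberated phenol out of basic side reactions.

Step 13
Reactants: 17 methyl 2-[2-(tert-butoxycarbonyl)-4-chloro-3-(methoxymethoxy)-5-methylphenoxy]-5-hydroxy-3-methoxybenzoate
Product: 18 isodihydromaldoxin, 3-chloro-2-hydroxy-6-[4-hydroxy-2-methoxy-6-(methoxycarbonyl)phenoxy]-4-methylbenzoic acid
Conditions: TFA–CH2Cl2–H2O (10:10:1), 0 °C to rt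
Reagents that add atoms: none
Why: Acidolysis removes the tert-butyl ester through the tert-butyl cation and hydrolyses the MOM acetal, while the methyl ester, aryl methyl ether, diaryl ether and aryl chloride are stable to trifluoroacetic acid.

**Compound list**

1 | 2,6-dihydroxy-4-methylbenzoic acid | Cc1cc(O)c(C(=O)O)c(O)c1 | starting material
2 | tert-butyl 2,6-dihydroxy-4-methylbenzoate | Cc1cc(O)c(C(=O)OC(C)(C)C)c(O)c1 | intermediate
3 | tert-butyl 3-chloro-2,6-dihydroxy-4-methylbenzoate | Cc1cc(O)c(C(=O)OC(C)(C)C)c(O)c1Cl | intermediate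
4 | tert-butyl 3-chloro-2-hydroxy-4-methyl-6-[(triisopropylsilyl)oxy]benzoate | Cc1cc(O[Si](C(C)C)(C(C)C)C(C)C)c(C(=O)OC(C)(C)C)c(O)c1Cl | intermediate
5 | tert-butyl 3-chloro-2-(methoxymethoxy)-4-methyl-6-[(triisopropylsilyl)oxy]benzoate (formed in the flask) | Cc1cc(O[Si](C(C)C)(C(C)C)C(C)C)c(C(=O)OC(C)(C)C)c(OCOC)c1Cl | intermediate
6 | tert-butyl 3-chloro-6-hydroxy-2-(methoxymethoxy)-4-methylbenzoate | Cc1cc(O)c(C(=O)OC(C)(C)C)c(OCOC)c1Cl | intermediate
7 | chelidonic acid (4-oxo-4H-pyran-2,6-dicarboxylic acid) | OC(=O)C1=CC(=O)C=C(C(=O)O)O1 | starting material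
8 | dimethyl 4-oxo-4H-pyran-2,6-dicarboxylate | COC(=O)C1=CC(=O)C=C(C(=O)OC)O1 | intermediate
9 | methyl 6-(hydroxymethyl)-4-oxo-4H-pyran-2-carboxylate | COC(=O)C1=CC(=O)C=C(CO)O1 | intermediate
10 | methyl 6-{[2-(tert-butoxycarbonyl)-4-chloro-3-(methoxymethoxy)-5-methylphenoxy]methyl}-4-oxo-4H-pyran-2-carboxylate | COC(=O)C1=CC(=O)C=C(COc2cc(C)c(Cl)c(OCOC)c2C(=O)OC(C)(C)C)O1 | intermediate
11 | 7-[2-(tert-butoxycarbonyl)-4-chloro-3-(methoxymethoxy)-5-methylphenoxy]-2,4,6-trioxoheptanoic acid (formed in the flask as its barium enolate) | OC(=O)C(=O)CC(=O)CC(=O)COc1cc(C)c(Cl)c(OCOC)c1C(=O)OC(C)(C)C | intermediate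
12 | 2-[2-(tert-butoxycarbonyl)-4-chloro-3-(methoxymethoxy)-5-methylphenoxy]-1-hydroxy-3,5-dioxocyclohexane-1-carboxylic acid (formed in the flask; diastereomer mixture, both centres lost on aromatisation) | OC(=O)C1(O)CC(=O)CC(=O)C1Oc1cc(C)c(Cl)c(OCOC)c1C(=O)OC(C)(C)C | intermediate
13 | 2-[2-(tert-butoxycarbonyl)-4-chloro-3-(methoxymethoxy)-5-methylphenoxy]-3,5-dihydroxybenzoic acid | OC(=O)c1cc(O)cc(O)c1Oc1cc(C)c(Cl)c(OCOC)c1C(=O)OC(C)(C)C | intermediate
14 | methyl 2-[2-(tert-butoxycarbonyl)-4-chloro-3-(methoxymethoxy)-5-methylphenoxy]-3,5-dihydroxybenzoate | COC(=O)c1cc(O)cc(O)c1Oc1cc(C)c(Cl)c(OCOC)c1C(=O)OC(C)(C)C | intermediate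
15 | methyl 2-[2-(tert-butoxycarbonyl)-4-chloro-3-(methoxymethoxy)-5-methylphenoxy]-3-hydroxy-5-[(triisopropylsilyl)oxy]benzoate | COC(=O)c1cc(O[Si](C(C)C)(C(C)C)C(C)C)cc(O)c1Oc1cc(C)c(Cl)c(OCOC)c1C(=O)OC(C)(C)C | intermediate
16 | methyl 2-[2-(tert-butoxycarbonyl)-4-chloro-3-(methoxymethoxy)-5-methylphenoxy]-3-methoxy-5-[(triisopropylsilyl)oxy]benzoate | COC(=O)c1cc(O[Si](C(C)C)(C(C)C)C(C)C)cc(OC)c1Oc1cc(C)c(Cl)c(OCOC)c1C(=O)OC(C)(C)C | intermediate
17 | methyl 2-[2-(tert-butoxycarbonyl)-4-chloro-3-(methoxymethoxy)-5-methylphenoxy]-5-hydroxy-3-methoxybenzoate | COC(=O)c1cc(O)cc(OC)c1Oc1cc(C)c(Cl)c(OCOC)c1C(=O)OC(C)(C)C | intermediate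
18 | isodihydromaldoxin, 3-chloro-2-hydroxy-6-[4-hydroxy-2-methoxy-6-(methoxycarbonyl)phenoxy]-4-methylbenzoic acid | COC(=O)c1cc(O)cc(OC)c1Oc1cc(C)c(Cl)c(O)c1C(=O)O | target

**Count and risks**

Total step count: 13. Longest linear sequence: 11 steps (steps 1, 2, 3, 4, 7, 8, 9, 10, 11, 12, 13).

Step 8. Retro-Claisen cleavage of the 2,4-dioxo acid (loss of the oxalyl unit), or re-closure of the open chain to the pyranone acid on acidification, may outrun the aldol closure. The fallback gives up building ring A and forms the ether at an aromatic carbon by Ullmann coupling. It sets out from phenol 6. Commercial methyl 3-hydroxy-5-methoxybenzoate would be brominated para to the hydroxyl (NBS, MeCN) to methyl 2-bromo-5-hydroxy-3-methoxybenzoate F1 and allylated (allyl bromide, K2CO3, acetone) to methyl 2-bromo-3-methoxy-5-(prop-2-en-1-yloxy)benzoate F2. Coupling of F2 with 6 (CuI, N,N-dimethylglycine, Cs2CO3, 1,4-dioxane, 100 °C, the ortho ester assisting the copper insertion) should give methyl 2-[2-(tert-butoxycarbonyl)-4-chloro-3-(methoxymethoxy)-5-methylphenoxy]-3-methoxy-5-(prop-2-en-1-yloxy)benzoate F3. Allyl transfer to morpholine with catalytic Pd(PPh3)4 would free the C5 hydroxyl, and the route is rejoined at 17.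

Step 10. The silyl chloride may fail to tell the two ring A hydroxyls apart, so that silylation spreads to O3 or to both oxygens. The fallback replaces steric control of a protection by sequential trapping of a dianion and uses no silicon. It sets out from diol 14, which is doubly deprotonated (NaH, 2.2 equiv, THF–DMF, −20 °C). MOMCl (1.0 equiv) should be taken by the unhindered and more basic O5 phenoxide, and MeI added to the same flask then methylates the remaining O3 phenoxide. This gives methyl 2-[2-(tert-butoxycarbonyl)-4-chloro-3-(methoxymethoxy)-5-methylphenoxy]-3-methoxy-5-(methoxymethoxy)benzoate F4. The acid treatment of step 13 removes the tert-butyl ester and both MOM groups and comes back to the route at target 18.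

Step 3. Silylation may occur at the chlorine-flanked hydroxyl or at both hydroxyls, so that the two ring B oxygens are not differentiated. The fallback makes the ether bond itself the differentiating event. It sets out from diol 3 and alcohol 9. The alcohol is converted by an Appel reaction (CBr4, PPh3, CH2Cl2, 0 °C) into methyl 6-(bromomethyl)-4-oxo-4H-pyran-2-carboxylate F5. The dianion of 3 (NaH, 2.2 equiv, DMF, 0 °C) is treated with one equivalent of F5; its O6 phenoxide is both less hindered and more basic than the chlorine-flanked one and should be alkylated first. The product would be tert-butyl 3-chloro-2-hydroxy-4-methyl-6-{[6-(methoxycarbonyl)-4-oxo-4H-pyran-2-yl]methoxy}benzoate F6. Methoxymethylation of its remaining phenol (NaH, MOMCl, THF) rejoins the route at 10.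

**Further compounds**

F1 | step 8 | methyl 2-bromo-5-hydroxy-3-methoxybenzoate | COC(=O)c1cc(O)cc(OC)c1Br
F2 | step 8 | methyl 2-bromo-3-methoxy-5-(prop-2-en-1-yloxy)benzoate | COC(=O)c1cc(OCC=C)cc(OC)c1Br
F3 | step 8 | methyl 2-[2-(tert-butoxycarbonyl)-4-chloro-3-(methoxymethoxy)-5-methylphenoxy]-3-methoxy-5-(prop-2-en-1-yloxy)benzoate | COC(=O)c1cc(OCC=C)cc(OC)c1Oc1cc(C)c(Cl)c(OCOC)c1C(=O)OC(C)(C)C
F4 | step 10 | methyl 2-[2-(tert-butoxycarbonyl)-4-chloro-3-(methoxymethoxy)-5-methylphenoxy]-3-methoxy-5-(methoxymethoxy)benzoate | COC(=O)c1cc(OCOC)cc(OC)c1Oc1cc(C)c(Cl)c(OCOC)c1C(=O)OC(C)(C)C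
F5 | step 3 | methyl 6-(bromomethyl)-4-oxo-4H-pyran-2-carboxylate | COC(=O)C1=CC(=O)C=C(CBr)O1
F6 | step 3 | tert-butyl 3-chloro-2-hydroxy-4-methyl-6-{[6-(methoxycarbonyl)-4-oxo-4H-pyran-2-yl]methoxy}benzoate | COC(=O)C1=CC(=O)C=C(COc2cc(C)c(Cl)c(O)c2C(=O)OC(C)(C)C)O1
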